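**Retrosynthetic overview**

1. Manassantin A (15) ⇒ C2-symmetric bisphenol oxolane 12 + 2 × racemic α-bromo ketone 13. Both aryl ether bonds come from SN2 alkylation; both carbinol/ether stereodiads come from one twofold dynamic-kinetic transfer hydrogenation.
2. 12 ⇒ 2-sulfonyl oxolane + arylzinc (aryl–C bond by oxocarbenium arylation, cis to the neighbouring methyl). Two such oxolane units are carried on one m-xylylene bis-ether, which is the benzyl-type protecting group of both phenols (7 + 2 × 8 ⇒ 11 ⇒ 2 × 12).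
3. Both oxolane rings ⇒ bis-homoallylic alcohol 4, by one twofold hydroxyl-directed branched hydroformylation with spontaneous double lactol closure (4 ⇒ 6).
4. 4 ⇒ linked bis-aldehyde 3 by twofold (Z)-crotylboration; 3 ⇒ 2 × vanillin 1 + dibromide 2.
5. Ring order: all arenes are bought; the two oxolane rings are closed together in step 3; no other ring is made.

Assumption: 1, 2, 8, 13 and all reagents are bought; the anomeric carbon of lactol, sulfone and acetal intermediates is carried as a mixture of both configurations; where a step uses a building block or reagent twice, the second equivalent is entered once more under "Reagents that add atoms" so that every atom of the product is accounted for.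

**Route**

Step 1
Reactants: 1 vanillin (2 equiv); 2 1,3-bis(bromomethyl)benzene (1 equiv)
Product: 3 1,3-bis[(4-formyl-2-methoxyphenoxy)methyl]benzene
Conditions: 1 (2.1 equiv), 2 (1 equiv), K2CO3 (2.5 equiv), DMF, 60 °C
Reagents that add atoms: vanillin 1, second equivalent, COc1cc(C=O)ccc1O
Why: Twofold Williamson ether synthesis in which two vanillin phenoxides each displace one benzylic bromide of 2 by SN2, the aldehydes being inert to K2CO3, so that one hydrogenolysable m-xylylene bis-ether protects two phenols; no stereocenter is formed.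

Step 2
Reactants: 3 1,3-bis[(4-formyl-2-methoxyphenoxy)methyl]benzene
Product: 4 1,3-bis({4-[(1S,2R)-1-hydroxy-2-methylbut-3-en-1-yl]-2-methoxyphenoxy}methyl)benzene
Conditions: cis-2-butene, n-BuLi, KOt-Bu, THF, −78 to −45 °C; (−)-Ipc2BOMe, −78 °C; BF3·OEt2; then 3 (0.4 equiv with respect to boron), −78 °C; NaOH, H2O2, 0 °C to rt
Reagents that add atoms: cis-2-butene, C/C=C\C (crotyl group for the first aldehyde); cis-2-butene, C/C=C\C (crotyl group for the second aldehyde); each is transferred as the crotyl group of (Z)-crotyl-B(Ipc)2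
Why: Twofold Brown asymmetric crotylboration through a closed chair Zimmerman–Traxler transition state, in which the (Z)-crotyl geometry gives the syn relationship and the isopinocampheyl groups of the (+)-α-pinene series direct addition to the Si face of each aldehyde, so both ends become (1S,2R) under reagent control.

Step 3
Reactants: 4 1,3-bis({4-[(1S,2R)-1-hydroxy-2-methylbut-3-en-1-yl]-2-methoxyphenoxy}methyl)benzene
Product: 6 1,3-bis({4-[(2S,3R,4R)-5-hydroxy-3,4-dimethyloxolan-2-yl]-2-methoxyphenoxy}methyl)benzene (both anomers), via bis(hydroxy aldehyde) 5 (not isolated)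
Conditions: Rh(acac)(CO)2 (4 mol %), 1-isopropyl-2-methoxy-3-phenyl-2,3-dihydro-1H-1,3-benzazaphosphole (40 mol %), p-TsOH (0.4 mol %), CO/H2 (1:1, 14 bar), benzene, 45 °C
Reagents that add atoms: carbon monoxide, [C-]#[O+] (for the first alkene); carbon monoxide, [C-]#[O+] (for the second alkene)
Why: Rhodium-catalysed hydroxyl-directed branched hydroformylation (scaffolding-ligand catalysis), in which the ligand exchanges its methoxy group for each carbinol oxygen and delivers Rh–H and CO so that the formyl group enters at the internal alkene carbon, the two γ-hydroxy aldehyde units of 5 then close to two five-membered lactol rings in the same operation, and the new methyl-bearing center is set anti to the neighbouring methyl in the cyclic transition state and, being alpha to the masked aldehyde, can also relax to this trans arrangement by ring–chain tautomerism.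

Step 4
Reactants: 6 1,3-bis({4-[(2S,3R,4R)-5-hydroxy-3,4-dimethyloxolan-2-yl]-2-methoxyphenoxy}methyl)benzene
Product: 7 1,3-bis({4-[(2S,3R,4R)-5-(benzenesulfonyl)-3,4-dimethyloxolan-2-yl]-2-methoxyphenoxy}methyl)benzene (both anomers)
Conditions: PhSO2H (3 equiv), CaCl2, CH2Cl2, rt
Reagents that add atoms: benzenesulfinic acid, O=S(O)c1ccccc1 (for the first lactol); benzenesulfinic acid, O=S(O)c1ccccc1 (for the second lactol)
Why: Ley lactol-to-2-sulfonyl ether exchange, in which the acid ionises each lactol to its oxocarbenium ion that is trapped at sulfur by the sulfinate while CaCl2 takes up water; the sulfonyl-bearing carbon forms as a mixture that does not matter because both anomers give the same cation in step 5.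

Step 5
Reactants: 7 1,3-bis({4-[(2S,3R,4R)-5-(benzenesulfonyl)-3,4-dimethyloxolan-2-yl]-2-methoxyphenoxy}methyl)benzene; 8 1-(benzyloxy)-4-bromo-2-methoxybenzene (one per sulfone, used in excess)
Product: 11 1,3-bis[(4-{(2S,3R,4R,5S)-5-[4-(benzyloxy)-3-methoxyphenyl]-3,4-dimethyloxolan-2-yl}-2-methoxyphenoxy)methyl]benzene, via arylmagnesium bromide 9 (not isolated), via arylzinc bromide 10 (not isolated)
Conditions: 8 (5 equiv), Mg, THF, rt; ZnBr2, THF; then 7, THF, rt
Reagents that add atoms: aryl bromide 8, second equivalent (for the second sulfone), COc1cc(Br)ccc1OCc1ccccc1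
Why: Ley-type substitution of a 2-sulfonyl cyclic ether by an arylzinc (Grignard formation, transmetalation, Lewis-acid ionisation of each sulfone to a five-membered oxocarbenium ion), in which the aryl group adds by inside attack on the envelope cation, syn to the adjacent C-methyl and anti to the aryl group across the ring oxygen, which sets C5 of each oxolane as S and gives the 2,3-cis-3,4-trans-4,5-cis array.

Step 6
Reactants: 11 1,3-bis[(4-{(2S,3R,4R,5S)-5-[4-(benzyloxy)-3-methoxyphenyl]-3,4-dimethyloxolan-2-yl}-2-methoxyphenoxy)methyl]benzene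
Product: 12 4,4'-[(2S,3R,4R,5S)-3,4-dimethyloxolane-2,5-diyl]bis(2-methoxyphenol)
Conditions: H2 (1 atm), Pd/C, EtOAc/MeOH, rt
Reagents that add atoms: none
Why: Catalytic hydrogenolysis of aryl benzyl ethers cleaves both linker C–O bonds and both benzyl ethers and releases two molecules of the C2-symmetric bisphenol 12 per molecule of 11, while the slower-reacting cyclic benzylic ether bonds of the oxolane and all four stereocenters stay intact under these mild neutral conditions.

Step 7
Reactants: 12 4,4'-[(2S,3R,4R,5S)-3,4-dimethyloxolane-2,5-diyl]bis(2-methoxyphenol) (1 equiv); 13 2-bromo-1-(3,4-dimethoxyphenyl)propan-1-one, racemic (2 equiv)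
Product: 14 2,2'-{[(2S,3R,4R,5S)-3,4-dimethyloxolane-2,5-diyl]bis[(2-methoxy-4,1-phenylene)oxy]}bis[1-(3,4-dimethoxyphenyl)propan-1-one] (mixture of epimers at both O–CH(CH3) carbons)
Conditions: 13 (2.4 equiv), K2CO3 (3 equiv), acetone, rt
Reagents that add atoms: bromo ketone 13, second equivalent (for the second phenol), CC(Br)C(=O)c1ccc(OC)c(OC)c1
Why: Twofold Williamson-type SN2 alkylation in which each of the two phenoxides of 12 displaces bromide from one molecule of the activated alpha-bromo ketone; the two new ether-bearing carbons form without control and are left as an epimeric mixture because they are epimerisable alpha to the ketone and are set in step 8.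

Step 8
Reactants: 14 2,2'-{[(2S,3R,4R,5S)-3,4-dimethyloxolane-2,5-diyl]bis[(2-methoxy-4,1-phenylene)oxy]}bis[1-(3,4-dimethoxyphenyl)propan-1-one]
Product: 15 manassantin A, (1R,2R)-1-(3,4-dimethoxyphenyl)-2-[4-[(2S,3R,4R,5S)-5-[4-[(1R,2R)-1-(3,4-dimethoxyphenyl)-1-hydroxypropan-2-yl]oxy-3-methoxyphenyl]-3,4-dimethyloxolan-2-yl]-2-methoxyphenoxy]propan-1-ol
Conditions: RuCl[(S,S)-TsDPEN](p-cymene) (5 mol %), HCO2H/DBU (2:3), DMF, 40 °C
Reagents that add atoms: none
Why: Proposed new method: twofold dynamic kinetic resolution by Noyori–Ikariya asymmetric transfer hydrogenation of an alpha-aryloxy aryl ketone, reasoned as follows: DBU enolises the alpha-aryloxy ketone faster than the electron-rich carbonyl is reduced so the ether carbon epimerises continuously, the (S,S)-TsDPEN ruthenium hydride attacks the carbonyl face that gives the 1R carbinol (aryl CH–π control, as for acetophenone), and of the two equilibrating epimers the 2R one reacts faster because hydride then enters anti to the aryloxy group in a non-chelated Felkin–Anh arrangement, giving the threo (1R,2R) unit in both arms; the closest known reactions are the dynamic-kinetic transfer hydrogenation of benzoin to (R,R)-hydrobenzoin by the same catalyst and of alpha-alkoxy beta-keto esters.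

**Compound list**

1 | vanillin (4-hydroxy-3-methoxybenzaldehyde) | COc1cc(C=O)ccc1O | starting material
2 | 1,3-bis(bromomethyl)benzene | BrCc1cccc(CBr)c1 | starting material
3 | 1,3-bis[(4-formyl-2-methoxyphenoxy)methyl]benzene | COc1cc(C=O)ccc1OCc1cccc(COc2ccc(C=O)cc2OC)c1 | intermediate
4 | 1,3-bis({4-[(1S,2R)-1-hydroxy-2-methylbut-3-en-1-yl]-2-methoxyphenoxy}methyl)benzene | C=C[C@@H](C)[C@H](O)c1ccc(OCc2cccc(COc3ccc(cc3OC)[C@@H](O)[C@H](C)C=C)c2)c(OC)c1 | intermediate
5 | 1,3-bis({4-[(1S,2R,3R)-1-hydroxy-2,3-dimethyl-4-oxobutyl]-2-methoxyphenoxy}methyl)benzene | O=C[C@H](C)[C@@H](C)[C@H](O)c1ccc(OCc2cccc(COc3ccc(cc3OC)[C@@H](O)[C@H](C)[C@@H](C)C=O)c2)c(OC)c1 | intermediate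
6 | 1,3-bis({4-[(2S,3R,4R)-5-hydroxy-3,4-dimethyloxolan-2-yl]-2-methoxyphenoxy}methyl)benzene, both anomers | OC1O[C@H](c2ccc(OCc3cccc(COc4ccc(cc4OC)[C@H]5OC(O)[C@H](C)[C@H]5C)c3)c(OC)c2)[C@H](C)[C@H]1C | intermediate
7 | 1,3-bis({4-[(2S,3R,4R)-5-(benzenesulfonyl)-3,4-dimethyloxolan-2-yl]-2-methoxyphenoxy}methyl)benzene, both anomers | O=S(=O)(c1ccccc1)C1O[C@H](c2ccc(OCc3cccc(COc4ccc(cc4OC)[C@H]5OC(S(=O)(=O)c6ccccc6)[C@H](C)[C@H]5C)c3)c(OC)c2)[C@H](C)[C@H]1C | intermediate
8 | 1-(benzyloxy)-4-bromo-2-methoxybenzene | COc1cc(Br)ccc1OCc1ccccc1 | starting material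
9 | [4-(benzyloxy)-3-methoxyphenyl]magnesium bromide | COc1cc([Mg]Br)ccc1OCc1ccccc1 | intermediate
10 | [4-(benzyloxy)-3-methoxyphenyl]zinc bromide | COc1cc([Zn]Br)ccc1OCc1ccccc1 | intermediate
11 | 1,3-bis[(4-{(2S,3R,4R,5S)-5-[4-(benzyloxy)-3-methoxyphenyl]-3,4-dimethyloxolan-2-yl}-2-methoxyphenoxy)methyl]benzene | c1ccccc1COc1ccc(cc1OC)[C@H]1O[C@H](c2ccc(OCc3cccc(COc4ccc(cc4OC)[C@H]5O[C@H](c6ccc(OCc7ccccc7)c(OC)c6)[C@H](C)[C@H]5C)c3)c(OC)c2)[C@H](C)[C@H]1C | intermediate
12 | 4,4'-[(2S,3R,4R,5S)-3,4-dimethyloxolane-2,5-diyl]bis(2-methoxyphenol) | COc1cc(ccc1O)[C@H]1O[C@H](c2ccc(O)c(OC)c2)[C@H](C)[C@H]1C | intermediate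
13 | 2-bromo-1-(3,4-dimethoxyphenyl)propan-1-one, racemic | CC(Br)C(=O)c1ccc(OC)c(OC)c1 | starting material
14 | 2,2'-{[(2S,3R,4R,5S)-3,4-dimethyloxolane-2,5-diyl]bis[(2-methoxy-4,1-phenylene)oxy]}bis[1-(3,4-dimethoxyphenyl)propan-1-one], epimeric at both O–CH(CH3) carbons | COc1ccc(cc1OC)C(=O)C(C)Oc1ccc(cc1OC)[C@H]1O[C@H](c2ccc(OC(C)C(=O)c3ccc(OC)c(OC)c3)c(OC)c2)[C@H](C)[C@H]1C | intermediate
15 | manassantin A | COc1ccc([C@@H](O)[C@@H](C)Oc2ccc([C@H]3O[C@H](c4ccc(O[C@H](C)[C@H](O)c5ccc(OC)c(OC)c5)c(OC)c4)[C@H](C)[C@H]3C)cc2OC)cc1OC | target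

**Summary**

Total step count: 8. Longest linear sequence: 8 steps (1 → 3 → 4 → 6 → 7 → 11 → 12 → 14 → 15).

Three steps most likely to fail, each with a fallback:

- **Step 3.** The directed hydroformylation may give some linear aldehyde (six-membered lactol) or poor control at the new methyl-bearing carbon. The fallback sets out from 4 and builds the same rings by enolate chemistry. Hydroboration of both vinyl groups (9-BBN, THF; NaOH, H2O2) gives the bis(1,4-diol) F1. TEMPO/PhI(OAc)2 closes both rings to the bis(cis-4-methyl-5-aryl lactone) F2. Methylation of both lactone enolates (LiN(SiMe3)2, MeI, THF, −78 °C), anti to the neighbouring methyl, gives the bis(3,4-trans-dimethyl lactone) F3. Reduction with i-Bu2AlH (CH2Cl2, −78 °C) comes back to the route at 6.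

- **Step 5.** The organozinc/sulfone coupling may stall at one arm or give a low cis ratio. The fallback sets out from 6. MeOH with pyridinium p-toluenesulfonate gives the bis(methyl acetal) F4. This is arylated by potassium [4-(benzyloxy)-3-methoxyphenyl]trifluoroborate F5 (from 8: n-BuLi, B(OMe)3; then KHF2) under BF3·OEt2 in MeCN at −40 °C. This boron-to-oxocarbenium aryl transfer replaces the zinc/sulfone pair and comes back to the route at 11.

- **Step 8.** Enolisation of 14 may be slower than its reduction, so the two arms would not converge. The fallback sets out from 12 and takes the ether stereocenter from the chiral pool. Friedel–Crafts acylation of 1,2-dimethoxybenzene with (S)-2-chloropropanoyl chloride (AlCl3, CH2Cl2, 0 °C) gives (S)-2-chloro-1-(3,4-dimethoxyphenyl)propan-1-one F6. Two equivalents of F6 alkylate 12 with inversion (K2CO3, acetone, 0 °C) to the (R,R)-bis-ketone F7. Substrate- and catalyst-matched reduction with the same ruthenium catalyst (HCO2H/Et3N 5:2, no DBU) comes back to the route at 15.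

**Further compounds**

F1 | step 3 | 1,3-bis({4-[(1S,2R)-1,4-dihydroxy-2-methylbutyl]-2-methoxyphenoxy}methyl)benzene | OCC[C@@H](C)[C@H](O)c1ccc(OCc2cccc(COc3ccc(cc3OC)[C@@H](O)[C@H](C)CCO)c2)c(OC)c1
F2 | step 3 | 1,3-bis({2-methoxy-4-[(2S,3R)-3-methyl-5-oxooxolan-2-yl]phenoxy}methyl)benzene | O=C1O[C@H](c2ccc(OCc3cccc(COc4ccc(cc4OC)[C@H]5OC(=O)C[C@H]5C)c3)c(OC)c2)[C@H](C)C1
F3 | step 3 | 1,3-bis({4-[(2S,3R,4R)-3,4-dimethyl-5-oxooxolan-2-yl]-2-methoxyphenoxy}methyl)benzene | O=C1O[C@H](c2ccc(OCc3cccc(COc4ccc(cc4OC)[C@H]5OC(=O)[C@H](C)[C@H]5C)c3)c(OC)c2)[C@H](C)[C@H]1C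
F4 | step 5 | 1,3-bis({2-methoxy-4-[(2S,3R,4R)-5-methoxy-3,4-dimethyloxolan-2-yl]phenoxy}methyl)benzene, both anomers | COC1O[C@H](c2ccc(OCc3cccc(COc4ccc(cc4OC)[C@H]5OC(OC)[C@H](C)[C@H]5C)c3)c(OC)c2)[C@H](C)[C@H]1C
F5 | step 5 | potassium [4-(benzyloxy)-3-methoxyphenyl]trifluoroborate | [K+].F[B-](F)(F)c1ccc(OCc2ccccc2)c(OC)c1
F6 | step 8 | (S)-2-chloro-1-(3,4-dimethoxyphenyl)propan-1-one | C[C@H](Cl)C(=O)c1ccc(OC)c(OC)c1
F7 | step 8 | 2,2'-{[(2S,3R,4R,5S)-3,4-dimethyloxolane-2,5-diyl]bis[(2-methoxy-4,1-phenylene)oxy]}bis[(2R)-1-(3,4-dimethoxyphenyl)propan-1-one] | COc1ccc(C(=O)[C@@H](C)Oc2ccc([C@H]3O[C@H](c4ccc(O[C@H](C)C(=O)c5ccc(OC)c(OC)c5)c(OC)c4)[C@H](C)[C@H]3C)cc2OC)cc1OC
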